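| setting | north-west | south-west | north-east | flask |
|---|---|---|---|---|
| substrate | 0.70 M | 1.1 M | 0.50 M | 0.50 M |
| reagent in the second phase | 0.50 M | 0.50 M | 0.25 M | 0.500 M |
| remark | run made earlier | run made earlier | run made earlier |  |
| time |  |  |  | 5.0 h |
| volume of the second phase over the first |  |  |  | 0.25 |

- north-west (time / h: target / %, substrate / %): 0.500: 4, 90; 1.50: 23, 60; 3.00: 28, 38; 4.00: 31, 29; 6.00: 23, 19
- south-west (time / h: target / %, substrate / %): 1.33: 15, 68; 2.50: 18, 51; 4.00: 17, 43; 5.00: 16, 41; 6.00: 12, 39
- north-east (time / h: target / %, substrate / %): 1.33: 16, 79; 2.50: 21, 65; 4.00: 23, 53; 5.00: 21, 45; 6.00: 15, 44

(each reading ± 2 percentage points)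

- the target and product in the second phase together standing at 5.0 h, as a percentage of the substrate charged
- part of the substrate charged that has reacted at 5.0 h

- amounts and yields of target count product in the second phase too
- in the second phase: reagent in the second phase, product in the second phase; everything else is in the first
- charges count per volume of the first phase; a concentration in a rate is the amount of a species over the volume of its own phase; every rate counts per litre of the first phase
- the earlier runs hold the two phases in the same ratio of volumes as the flask asked about

At early times in the north-east run, 76.2% of the reacted substrate stands as target, but at 5.00 h the share, the selectivity on reacted substrate, has fallen to 38.2%. We therefore read one quantity: the natural log of reacted substrate over target, divided by the time, so that target is reacted substrate times e to the minus this rate times the time. The north-east run reads 0.193 /h for this fading rate, and the south-west run, with more substrate and more reagent in the second phase charged, reads a faster one, 0.261 /h.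

So we solve two extreme versions of the flask. In the harsh one, substrate lingers as in the north-east run and the target fades at that run's rate. In the gentle one, the line through these two readings against substrate charged is run back to no substrate, though the two runs differ in reagent in the second phase too, giving 0.136 /h. The north-west substrate decay, carried forward to 5.0 h, puts about 78.7% reacted, more than the north-east run's 55.0%. By this reckoning of ours less substrate stands in the flask than in the north-east run, yet 21.3% of it remains, so we place the flask between the extremes, from 30.0% to 39.9% target.

The forecast gives 33% (25% to 41%) target and 80% (72% to 87%) reacted, on the ground that “Selectivity improves at lower substrate”.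

The flask gives 38.5% target with 83.2% reacted.

    reagent in the reaction phase ⇌ reagent in the second phase, rate k1*([reagent in the reaction phase] - [reagent in the second phase]/K1) per volume of the first phase (partition coefficient = 2.30, kL = 1.70 × 10⁻⁴ /s)
    substrate + reagent in the reaction phase → target (k = 6.70 × 10⁻⁴ /M/s)
    target ⇌ product in the second phase, rate k3*([target] - [product in the second phase]/K3) per volume of the first phase (partition coefficient = 3.10, kL = 2.50 × 10⁻⁴ /s)
    target → decomposed product (k = 5.20 × 10⁻⁵ /s)
    substrate + target → side product (k = 2.00 × 10⁻⁴ /M/s)

At 5.0 h the flask holds 26.9% side product, each of these counted as two, and 17.8% decomposed product. The flask's fading rate is 0.154 /h, less than the harsh rate and more than the gentle one. Stopped at 3.0 h, the same flask has 67.7% reacted, so the two rates give 37.9% to 45.0% target, and it holds 39.0%.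

The runs were generated by integration with constants of no real substance, noise included.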